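**Plan**
- The last disconnection strips twelve O-methyl groups; before that, the A-B biaryl bond is cut (Suzuki-Miyaura) to a monobrominated, fully methylated B-C-D terphenyl and 2,4,6-trimethoxyphenylboronic acid.
- The B-C and C-D bonds are then cut together. In ring C the carbons bearing rings B and D flank one hydroxyl, with chlorine para to it, so they are the two equivalent ortho C-H positions of 4-chloro-3,5-dimethoxyphenol.
- Forward: the ring C phenol comes from 2-chloro-1,3-dimethoxybenzene by C-H borylation/oxidation, and the aryllead reagent from 1,3,5-trimethoxybenzene and Pb(OAc)4. Two-fold ortho-arylation joins B-C-D, followed by O-methylation, monobromination of a terminal ring, coupling of ring A and global demethylation.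
- All four benzene rings are bought and no ring is formed. The target has no stereocentre, and no axial configuration is controlled.

Key step: step 3

Assumption: the target structure carries no axial descriptor, so the B-C axis (four ortho oxygens between two unsymmetrical rings) is treated as configurationally unspecified, and 10, 12 and 13 are handled as racemic or freely interconverting material.

**Step 1**
Reactants: 1 2-chloro-1,3-dimethoxybenzene
Product: 3 4-chloro-3,5-dimethoxyphenol, via aryl pinacol boronate 2 (not isolated)
Conditions: [Ir(OMe)(cod)]2 (1.5 mol %), 4,4'-di-tert-butyl-2,2'-bipyridine (3 mol %), B2pin2 (0.6 equiv), THF, 80 °C; then Oxone (2KHSO5·KHSO4·K2SO4), acetone/H2O, 0 °C to rt, short contact; NaHSO3 quench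
Reagents that add atoms: potassium peroxymonosulfate (oxidant of Oxone), [K+].OOS(=O)(=O)[O-]; bis(pinacolato)diboron, CC1(C)OB(OC1(C)C)B1OC(C)(C)C(C)(C)O1 (boron of intermediate 2 only)
Why: Iridium-catalysed C-H borylation is sterically controlled and should take the one C-H of 1 that has no ortho substituent (C5, para to chlorine, leaving the C-Cl bond untouched), and oxidation of the C-B bond by peroxymonosulfate in the same flask (one-pot borylation/oxidation to phenols) then gives 3 as a single regioisomer, which chlorination of 3,5-dimethoxyphenol would not guarantee.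

**Step 2**
Reactants: 4 1,3,5-trimethoxybenzene; 5 lead tetraacetate
Product: 6 2,4,6-trimethoxyphenyllead triacetate
Conditions: Pb(OAc)4 (1.0 equiv), CHCl3, rt, dark; crystallisation
Reagents that add atoms: none
Why: Direct electrophilic plumbation by tetravalent lead is facile for this triply activated arene and gives the crystalline aryllead triacetate in one operation, the three C-H positions of 4 being equivalent and the metalated ring being deactivated toward a second plumbation.

**Step 3**
Reactants: 3 4-chloro-3,5-dimethoxyphenol; 6 2,4,6-trimethoxyphenyllead triacetate (2.5 equiv)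
Product: 8 4-chloro-3,5-dimethoxy-2,6-bis(2,4,6-trimethoxyphenyl)phenol, via monoarylated phenol 7 (not isolated)
Conditions: pyridine (7.5 equiv), CHCl3, 40 °C, then 60 °C
Reagents that add atoms: none
Why: Assisted by pyridine, the phenol displaces acetate on the tetravalent lead of 6 to give an aryl(aryloxy)lead diacetate, and ligand coupling within this species transfers the 2,4,6-trimethoxyphenyl group to the ortho carbon with loss of Pb(OAc)2 (divalent lead); the 6-aryl-cyclohexa-2,4-dienone so formed tautomerises to phenol 7, which passes through the same sequence at its remaining ortho C-H to give 8. The closest known reaction is the Pinhey ortho-arylation of electron-rich phenols with aryllead triacetates, which tolerates di-ortho-methoxylated aryl groups and has been used for two-fold arylation of 3,5-disubstituted phenols. No ring is closed and no stereocentre is created; the two new bonds are the B-C and C-D biaryl bonds. The step needs C- over O-arylation and ortho over para attack: the O-Pb link confines aryl transfer to the ortho carbons, the para carbon is blocked by chlorine, and the two ortho sites are equivalent, so only one mono- and one bis-arylated product can arise. The donating 3,5-dimethoxy pattern should keep the ortho carbon nucleophilic enough for the second, more hindered transfer, which is driven by the excess of 6 and the higher final temperature.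

**Step 4**
Reactants: 8 4-chloro-3,5-dimethoxy-2,6-bis(2,4,6-trimethoxyphenyl)phenol
Product: 9 2-chloro-1,3,5-trimethoxy-4,6-bis(2,4,6-trimethoxyphenyl)benzene
Conditions: MeI, Cs2CO3, DMF, rt to 40 °C
Reagents that add atoms: iodomethane, CI
Why: Williamson O-alkylation of the cesium phenoxide with iodomethane is a dependable way to methylate 2,6-diarylphenols, and capping the only free hydroxyl keeps ring C from ipso attack or oxidation in the bromination that follows, all twelve methyl ethers then leaving together at the end.

**Step 5**
Reactants: 9 2-chloro-1,3,5-trimethoxy-4,6-bis(2,4,6-trimethoxyphenyl)benzene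
Product: 10 4-(3-bromo-2,4,6-trimethoxyphenyl)-2-chloro-1,3,5-trimethoxy-6-(2,4,6-trimethoxyphenyl)benzene (one bromine on one terminal ring, between two methoxy groups)
Conditions: NBS (0.8 equiv), MeCN, −20 °C to 0 °C; unreacted 9 recovered and recycled
Reagents that add atoms: N-bromosuccinimide, O=C1CCC(=O)N1Br
Why: Electrophilic aromatic bromination with NBS can only occur on the terminal rings because ring C is hexasubstituted, the four remaining C-H positions (each between two methoxy groups and para to a third) are equivalent so any single substitution gives 10, and keeping NBS below one equivalent with recovery of 9 should hold back the statistically unavoidable second bromination on the other terminal ring.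

**Step 6**
Reactants: 10 4-(3-bromo-2,4,6-trimethoxyphenyl)-2-chloro-1,3,5-trimethoxy-6-(2,4,6-trimethoxyphenyl)benzene; 11 2,4,6-trimethoxyphenylboronic acid (3 equiv, added in portions)
Product: 12 2-chloro-1,3,5-trimethoxy-4-(2,4,6-trimethoxyphenyl)-6-[2,4,6-trimethoxy-3-(2,4,6-trimethoxyphenyl)phenyl]benzene (dodecamethyl ether of the target)
Conditions: Pd2(dba)3 (5 mol %), SPhos (2-dicyclohexylphosphino-2',6'-dimethoxybiphenyl, 20 mol %), K3PO4, degassed toluene/H2O, 100 °C
Reagents that add atoms: none
Why: Suzuki-Miyaura coupling with a zerovalent palladium catalyst carrying the bulky dialkylbiarylphosphine SPhos is the established way to tetra-ortho-substituted biaryls, oxidative addition should take the C-Br bond ahead of the C-Cl bond buried between two methoxy groups on hexasubstituted ring C, and the excess of 11 added in portions offsets its protodeboronation.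

**Step 7**
Reactants: 12 dodecamethyl ether of the target
Product: 13 CNP0271703.0, 2-chloro-4-(2,4,6-trihydroxyphenyl)-6-[2,4,6-trihydroxy-3-(2,4,6-trihydroxyphenyl)phenyl]benzene-1,3,5-triol
Conditions: BBr3 (about 3 equiv per OMe), CH2Cl2, −78 °C to rt; ice/H2O quench; Sephadex LH-20 (MeOH) under argon
Reagents that add atoms: none
Why: Lewis-acid ether cleavage with BBr3 (O-B coordination, then bromide attack on methyl) should remove all twelve methyl groups, since aryl methyl ethers flanked by aryl groups are cleaved readily by this reagent while the aryl chloride and the three biaryl bonds are inert to it.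

**Compound list**
1 | 2-chloro-1,3-dimethoxybenzene | COc1cccc(OC)c1Cl | starting material
2 | 2-(4-chloro-3,5-dimethoxyphenyl)-4,4,5,5-tetramethyl-1,3,2-dioxaborolane | COc1cc(B2OC(C)(C)C(C)(C)O2)cc(OC)c1Cl | intermediate
3 | 4-chloro-3,5-dimethoxyphenol | COc1cc(O)cc(OC)c1Cl | intermediate
4 | 1,3,5-trimethoxybenzene | COc1cc(OC)cc(OC)c1 | starting material
5 | lead tetraacetate | CC(=O)O[Pb](OC(C)=O)(OC(C)=O)OC(C)=O | starting material
6 | 2,4,6-trimethoxyphenyllead triacetate | COc1cc(OC)c([Pb](OC(C)=O)(OC(C)=O)OC(C)=O)c(OC)c1 | intermediate
7 | 4-chloro-3,5-dimethoxy-2-(2,4,6-trimethoxyphenyl)phenol | COc1cc(OC)c(-c2c(O)cc(OC)c(Cl)c2OC)c(OC)c1 | intermediate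
8 | 4-chloro-3,5-dimethoxy-2,6-bis(2,4,6-trimethoxyphenyl)phenol | COc1cc(OC)c(-c2c(O)c(-c3c(OC)cc(OC)cc3OC)c(OC)c(Cl)c2OC)c(OC)c1 | intermediate
9 | 2-chloro-1,3,5-trimethoxy-4,6-bis(2,4,6-trimethoxyphenyl)benzene | COc1cc(OC)c(-c2c(OC)c(-c3c(OC)cc(OC)cc3OC)c(OC)c(Cl)c2OC)c(OC)c1 | intermediate
10 | 4-(3-bromo-2,4,6-trimethoxyphenyl)-2-chloro-1,3,5-trimethoxy-6-(2,4,6-trimethoxyphenyl)benzene | COc1cc(OC)c(-c2c(OC)c(-c3c(OC)cc(OC)c(Br)c3OC)c(OC)c(Cl)c2OC)c(OC)c1 | intermediate
11 | 2,4,6-trimethoxyphenylboronic acid | COc1cc(OC)c(B(O)O)c(OC)c1 | starting material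
12 | 2-chloro-1,3,5-trimethoxy-4-(2,4,6-trimethoxyphenyl)-6-[2,4,6-trimethoxy-3-(2,4,6-trimethoxyphenyl)phenyl]benzene | COc1cc(OC)c(-c2c(OC)cc(OC)c(-c3c(OC)c(Cl)c(OC)c(-c4c(OC)cc(OC)cc4OC)c3OC)c2OC)c(OC)c1 | intermediate
13 | CNP0271703.0, 2-chloro-4-(2,4,6-trihydroxyphenyl)-6-[2,4,6-trihydroxy-3-(2,4,6-trihydroxyphenyl)phenyl]benzene-1,3,5-triol | Oc1cc(O)c(-c2c(O)cc(O)c(-c3c(O)c(Cl)c(O)c(-c4c(O)cc(O)cc4O)c3O)c2O)c(O)c1 | target

**Count**
Total steps: 7. Longest linear sequence: 6 steps (steps 1, 3, 4, 5, 6, 7 from compound 1); step 2 is a one-step branch.

**Steps most likely to fail**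

Step 3 (two-fold arylation). The second ligand coupling may stall at the monoarylated stage, because the already ortho-arylated aryloxide must bind a lead centre that carries a di-ortho-methoxylated aryl group. Meanwhile reagent 6 would be consumed by protodeplumbation and homocoupling. The fallback sets out from 3 and comes back at 9, forming the same B-C and C-D bonds by cross-coupling. Phenol 3 is brominated at both ortho positions (NBS, 2.1 equiv, MeCN, 0 °C) to 2,6-dibromo-4-chloro-3,5-dimethoxyphenol F1. F1 is O-methylated (MeI, K2CO3, acetone) to 1,3-dibromo-5-chloro-2,4,6-trimethoxybenzene F2. F2 is then coupled twice with boronic acid 11 (Pd2(dba)3, SPhos, K3PO4, toluene, 100 °C), the two C-Br bonds reacting ahead of C-Cl, to give 9 without passing through 8.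

Step 6 (hindered Suzuki-Miyaura coupling). Protodeboronation of the 2,6-dimethoxylated boronic acid 11 may outrun transmetalation onto the crowded arylpalladium bromide, leaving 10 unreacted or reduced back to 9. The fallback sets out from 10 and comes back at 12 by a Negishi coupling, whose nucleophile cannot protodeboronate. Arene 4 is lithiated between two methoxy groups (n-BuLi, THF, 0 °C to rt) to 2,4,6-trimethoxyphenyllithium F3. F3 is transmetalated with ZnCl2 to (2,4,6-trimethoxyphenyl)zinc chloride F4. F4 is coupled with 10 using Pd2(dba)3 and RuPhos (2-dicyclohexylphosphino-2',6'-diisopropoxybiphenyl) in THF/NMP at 70 °C to give 12.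

Step 7 (global demethylation). Cleavage of the ethers buried between two aryl groups may stop short of completion, and the free dodecaphenol may oxidise in air or be lost on the stationary phase during purification. The fallback sets out from 12 and comes back at 13 by isolating through a stable derivative. After the BBr3 treatment the crude polyphenol is not purified but peracetylated (Ac2O, pyridine, DMAP, rt) to the dodecaacetate of 13 F5. F5 can be chromatographed on silica, where partly methylated material should separate. Acid-catalysed methanolysis (HCl generated from AcCl in degassed MeOH, rt) then releases 13 with only volatile co-products.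

**Further compounds**
F1 | step 3 | 2,6-dibromo-4-chloro-3,5-dimethoxyphenol | COc1c(Cl)c(OC)c(Br)c(O)c1Br
F2 | step 3 | 1,3-dibromo-5-chloro-2,4,6-trimethoxybenzene | COc1c(Cl)c(OC)c(Br)c(OC)c1Br
F3 | step 6 | 2,4,6-trimethoxyphenyllithium | [Li]c1c(OC)cc(OC)cc1OC
F4 | step 6 | (2,4,6-trimethoxyphenyl)zinc chloride | COc1cc(OC)c([Zn]Cl)c(OC)c1
F5 | step 7 | dodecaacetate of 13 | CC(=O)Oc1cc(OC(C)=O)c(-c2c(OC(C)=O)cc(OC(C)=O)c(-c3c(OC(C)=O)c(Cl)c(OC(C)=O)c(-c4c(OC(C)=O)cc(OC(C)=O)cc4OC(C)=O)c3OC(C)=O)c2OC(C)=O)c(OC(C)=O)c1
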